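**Retrosynthetic overview**

1. 26 ⇐ diol 23 (one Dess–Martin oxidation makes both the C8 aldehyde and the C2' ketone) ⇐ triol 21 (palmitoylation of C7–CH2OH) ⇐ lactone 18; the C7 and C8 benzylic carbons travel as a γ-lactone (phthalide) fused to the benzene ring.
2. Side chain: the C2'–C3' bond comes from aldehyde 18 and an isobutenyl Grignard reagent; C1'–C2' is the second vinyl group of 14 (hydroboration); C3–C4 comes from C3=C4 (hydrogenation).
3. Key disconnection C3=C4 of the pyran ring: enantioselective ring-closing metathesis of the achiral triene 13 closes the pyran ring and sets C2, the only stereocentre. Enabling feature: C2 bears O1, CH3 and two carbon arms, C3 (pyran ring) and C1' (side chain), that can both be vinyl groups, so C2 is a prochiral divinyl carbinol carbon and the vinyl group on C4a selects one arm.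
4. 13 ⇐ phenol 5 + diynol 9 (copper-catalysed etherification at the tertiary propargylic carbon, then semihydrogenation); 5 ⇐ 5,7-dimethoxyphthalide 1.
5. Order of rings: the benzene and lactone rings are purchased in 1; the pyran ring is formed in step 7; the lactone ring is opened by reduction in step 11.

Key step: step 7

Remark: chroman numbering of the target (O1, C2, C3, C4, C4a, C5–C8, C8a; side chain C1'–C4') is used for the corresponding atoms of all intermediates. The target is (S) at C2; intermediates 14–16 are (R) only because the ring sp2 carbon C3 outranks the side arm. 5,7-Dimethoxyphthalide is taken as a catalogue compound.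

**Route**

Step 1
Reactants: 1 5,7-dimethoxyphthalide
Product: 2 7-hydroxy-5-methoxyphthalide
Conditions: BCl3 (1.5 equiv), CH2Cl2, −78 °C → rt; aq. NaHCO3
Reagents that add atoms: none
Why: BCl3 chelated between the lactone C=O and the neighbouring C7 methoxy oxygen cleaves only that ether (chelation-controlled Lewis-acid demethylation of an ortho-carbonyl aryl methyl ether), so the methoxy group that becomes the C5 OMe of the target stays.

Step 2
Reactants: 2 7-hydroxy-5-methoxyphthalide
Product: 4 6-formyl-7-hydroxy-5-methoxyphthalide, via hydroxymethylphenol 3 (not isolated)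
Conditions: MgCl2, Et3N, (CH2O)n, MeCN, reflux
Reagents that add atoms: paraformaldehyde (source of formaldehyde), C=O
Why: the magnesium phenoxide delivers formaldehyde to the only free ortho carbon (between OH and OMe) and a second formaldehyde oxidises the benzylic alkoxide by hydride transfer (Casnati–Skattebøl ortho-formylation), so the para position is not attacked.

Step 3
Reactants: 4 6-formyl-7-hydroxy-5-methoxyphthalide
Product: 5 7-hydroxy-5-methoxy-6-vinylphthalide
Conditions: Ph3PCH3Br (2.5 equiv), KOtBu (2.4 equiv), THF, 0 °C → rt; aq. NH4Cl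
Reagents that add atoms: methyltriphenylphosphonium bromide, C[P+](c1ccccc1)(c1ccccc1)c1ccccc1.[Br-]
Why: Wittig methylenation of the aryl aldehyde proceeds on the phenoxide with excess non-stabilised ylide, which does not attack the lactone at or below room temperature.

Step 4
Reactants: 6 ethyl acetate; 7 ethynylmagnesium bromide
Product: 9 3-methylpenta-1,4-diyn-3-ol, via but-3-yn-2-one 8 (not isolated)
Conditions: 7 (2.2 equiv, 0.5 M in THF), THF, 0 °C → rt; aq. NH4Cl
Reagents that add atoms: none
Why: double Grignard addition of the acetylide to the ester gives the tertiary alcohol because the ynone formed first is more electrophilic than the ester; the product is achiral.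

Step 5
Reactants: 5 7-hydroxy-5-methoxy-6-vinylphthalide; 9 3-methylpenta-1,4-diyn-3-ol
Product: 11 5-methoxy-7-[(3-methylpenta-1,4-diyn-3-yl)oxy]-6-vinylphthalide, via trifluoroacetate 10 (not isolated)
Conditions: 9, (CF3CO)2O, DBU, MeCN, −5 °C; then 5, DBU, CuCl2·2H2O (1 mol %), MeCN, −5 → 0 °C, N2
Reagents that add atoms: none
Why: in this copper-catalysed propargylic etherification a copper acetylide of the tertiary trifluoroacetate ionises to a copper allenylidene, which the phenoxide captures at the tertiary carbon below 0 °C, a reaction type established for hindered aryl 1,1-dialkylpropargyl ethers; the product is achiral.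

Step 6
Reactants: 11 5-methoxy-7-[(3-methylpenta-1,4-diyn-3-yl)oxy]-6-vinylphthalide
Product: 13 5-methoxy-7-[(3-methylpenta-1,4-dien-3-yl)oxy]-6-vinylphthalide, via enyne 12 (not isolated)
Conditions: H2 (1 atm), Pd/CaCO3 poisoned with Pb(OAc)2 (Lindlar catalyst), quinoline, EtOAc, rt, stopped after 2 equiv H2
Reagents that add atoms: none
Why: semihydrogenation over poisoned Pd stops each terminal alkyne at the alkene and should leave the aryl vinyl group and the tertiary C–O bond intact; the product is achiral because both arms end as vinyl groups.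

Step 7
Reactants: 13 5-methoxy-7-[(3-methylpenta-1,4-dien-3-yl)oxy]-6-vinylphthalide
Product: 14 (R)-5-methoxy-2-methyl-2-vinyl-2H-furo[3,4-h]chromen-9(7H)-one
Conditions: Mo(N-2,6-i-Pr2C6H3)(=CHCMe2Ph)[3,3'-di-tert-butyl-5,5',6,6'-tetramethylbiphenyl-2,2'-diolate] (5–10 mol %, enantiomer chosen for the R configuration of 14), C6H6 (0.02 M), 22 → 50 °C, N2, ethene vented, dark
Reagents that add atoms: none
Why: Proposed new method: the Mo alkylidene exchanges onto the aryl vinyl group (future C4), and the Mo benzylidene then adds across one of the two enantiotopic vinyl groups on the carbinol carbon (future C2) to give a molybdacyclobutane that collapses with loss of ethene, forming C3=C4 and closing the pyran ring as a 6-membered ring-closing metathesis. The closest known reaction types are the Mo-catalysed enantioselective desymmetrising ring-closing metathesis of tertiary ethers of 1,4-dien-3-ols to 2,2-disubstituted dihydrofurans and dihydropyrans, and the ring-closing metathesis of 2-vinylphenyl tert-allyl ethers to 2,2-disubstituted 2H-chromenes; their combination on an aryl 1,4-dien-3-yl ether has not been shown. The only new stereocentre, C2, is set under catalyst control, because the chiral biphenolate and the arylimido ligand should let the metallacycle form on one vinyl group only; the sense of induction cannot be taken over with certainty from the dihydrofuran cases, so the catalyst enantiomer that gives (R)-14 is to be fixed by correlation in the first run. The step needs group selectivity between the two vinyl groups, ring closure in preference to cross-metathesis, and no later equilibration; high dilution, removal of ethene and the low reactivity of the remaining vinyl group on a fully substituted carbon should secure this. The lactone is the only carbonyl group present, because a free aldehyde would be olefinated by the Mo alkylidene.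

Step 8
Reactants: 14 (R)-5-methoxy-2-methyl-2-vinyl-2H-furo[3,4-h]chromen-9(7H)-one
Product: 16 (R)-2-(2-hydroxyethyl)-5-methoxy-2-methyl-2H-furo[3,4-h]chromen-9(7H)-one, via alkylborane 15 (not isolated)
Conditions: 9-BBN (1.3 equiv), THF, 0 °C → rt; then 30% H2O2, pH 7 buffer (KH2PO4/Na2HPO4), 0 °C → rt, dark
Reagents that add atoms: hydrogen peroxide, OO
Why: in this anti-Markovnikov hydroboration–oxidation 9-BBN should react with the terminal vinyl group much faster than with the cis-disubstituted ring alkene and does not reduce the lactone; C2 is not touched.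

Step 9
Reactants: 16 (R)-2-(2-hydroxyethyl)-5-methoxy-2-methyl-2H-furo[3,4-h]chromen-9(7H)-one
Product: 17 (S)-2-(2-hydroxyethyl)-5-methoxy-2-methyl-3,4-dihydro-2H-furo[3,4-h]chromen-9(7H)-one
Conditions: H2 (1 atm), 5% Pd/C, EtOAc, rt
Reagents that add atoms: none
Why: heterogeneous catalytic hydrogenation saturates the styrene-type C3=C4 bond while the lactone CH2–O bond resists hydrogenolysis under neutral conditions at 1 atm; this removes the 2H-chromene that could racemise C2 by electrocyclic ring opening (the descriptor changes to S only by the priority rules).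

Step 10
Reactants: 17 (S)-2-(2-hydroxyethyl)-5-methoxy-2-methyl-3,4-dihydro-2H-furo[3,4-h]chromen-9(7H)-one
Product: 18 (S)-2-(5-methoxy-2-methyl-9-oxo-3,4,7,9-tetrahydro-2H-furo[3,4-h]chromen-2-yl)acetaldehyde
Conditions: Dess–Martin periodinane, NaHCO3, CH2Cl2, 0 °C
Reagents that add atoms: none
Why: Dess–Martin oxidation under buffered, non-basic conditions gives the β-aryloxy aldehyde without β-elimination of the phenoxide, which would open the pyran ring and racemise C2.

Step 11
Reactants: 18 (S)-2-(5-methoxy-2-methyl-9-oxo-3,4,7,9-tetrahydro-2H-furo[3,4-h]chromen-2-yl)acetaldehyde; 19 2-methylprop-1-en-1-ylmagnesium bromide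
Product: 21 1-[(2S)-7,8-bis(hydroxymethyl)-5-methoxy-2-methylchroman-2-yl]-4-methylpent-3-en-2-ol, via hydroxy lactone 20 (not isolated)
Conditions: 19 (1.1 equiv), THF, −78 °C; then LiAlH4 (1.5 equiv), −78 → 0 °C; aq. potassium sodium tartrate
Reagents that add atoms: none
Why: Grignard 1,2-addition to the aliphatic aldehyde at −78 °C should outrun attack on the hindered lactone and enolisation, and LiAlH4 then reduces the lactone to the diol; the new carbinol centre forms without control and both epimers are carried on because step 13 oxidises it away.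

Step 12
Reactants: 21 1-[(2S)-7,8-bis(hydroxymethyl)-5-methoxy-2-methylchroman-2-yl]-4-methylpent-3-en-2-ol; 22 vinyl palmitate
Product: 23 [(2S)-8-(hydroxymethyl)-2-(2-hydroxy-4-methylpent-3-en-1-yl)-5-methoxy-2-methylchroman-7-yl]methyl hexadecanoate
Conditions: immobilised Candida antarctica lipase B, 22 (3 equiv), t-BuOMe, 4 Å molecular sieves, 35 °C
Reagents that add atoms: none
Why: lipase-catalysed transesterification with an irreversible vinyl ester donor should acylate the least hindered primary hydroxyl (C7–CH2OH, one ortho hydrogen) and leave C8–CH2OH (two ortho substituents) and the hindered secondary allylic alcohol.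

Step 13
Reactants: 23 [(2S)-8-(hydroxymethyl)-2-(2-hydroxy-4-methylpent-3-en-1-yl)-5-methoxy-2-methylchroman-7-yl]methyl hexadecanoate
Product: 26 [(2S)-8-formyl-5-methoxy-2-methyl-2-(4-methyl-2-oxopent-3-en-1-yl)chroman-7-yl]methyl hexadecanoate, via hydroxy aldehyde 24 (not isolated), via keto alcohol 25 (not isolated)
Conditions: Dess–Martin periodinane (2.6 equiv), NaHCO3, CH2Cl2, 0 °C → rt
Reagents that add atoms: none
Why: Dess–Martin oxidation converts the benzylic primary and the allylic secondary alcohol in one operation, and the buffered conditions avoid retro-oxa-Michael opening of the β-aryloxy ketone, so C2 keeps its configuration and both carbinol epimers converge on one product.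

**Compound list**

1 | 5,7-dimethoxyphthalide (5,7-dimethoxy-3H-isobenzofuran-1-one) | O=C1OCc2cc(OC)cc(OC)c12 | starting material
2 | 7-hydroxy-5-methoxyphthalide | O=C1OCc2cc(OC)cc(O)c12 | intermediate
3 | 7-hydroxy-6-(hydroxymethyl)-5-methoxyphthalide (formed in the flask) | O=C1OCc2cc(OC)c(CO)c(O)c12 | intermediate
4 | 6-formyl-7-hydroxy-5-methoxyphthalide | O=C1OCc2cc(OC)c(C=O)c(O)c12 | intermediate
5 | 7-hydroxy-5-methoxy-6-vinylphthalide | O=C1OCc2cc(OC)c(C=C)c(O)c12 | intermediate
6 | ethyl acetate | CCOC(C)=O | starting material
7 | ethynylmagnesium bromide | C#C[Mg]Br | starting material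
8 | but-3-yn-2-one (formed in the flask) | CC(=O)C#C | intermediate
9 | 3-methylpenta-1,4-diyn-3-ol | C#CC(C)(O)C#C | intermediate
10 | 3-methylpenta-1,4-diyn-3-yl trifluoroacetate (formed in the flask) | C#CC(C)(OC(=O)C(F)(F)F)C#C | intermediate
11 | 5-methoxy-7-[(3-methylpenta-1,4-diyn-3-yl)oxy]-6-vinylphthalide | O=C1OCc2cc(OC)c(C=C)c(OC(C)(C#C)C#C)c12 | intermediate
12 | rac-5-methoxy-7-[(3-methylpent-1-en-4-yn-3-yl)oxy]-6-vinylphthalide (formed in the flask) | O=C1OCc2cc(OC)c(C=C)c(OC(C)(C=C)C#C)c12 | intermediate
13 | 5-methoxy-7-[(3-methylpenta-1,4-dien-3-yl)oxy]-6-vinylphthalide (achiral triene) | O=C1OCc2cc(OC)c(C=C)c(OC(C)(C=C)C=C)c12 | intermediate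
14 | (R)-5-methoxy-2-methyl-2-vinyl-2H-furo[3,4-h]chromen-9(7H)-one (2H-chromene with a γ-lactone fused at C7–C8, C=O on C8, OCH2 on C7) | O=C1OCc2cc(OC)c3c(c12)O[C@](C)(C=C)C=C3 | intermediate
15 | B-alkyl-9-borabicyclo[3.3.1]nonane adduct of 14 at the terminal vinyl carbon (formed in the flask) | O=C1OCc2cc(OC)c3c(c12)O[C@](C)(CCB1C2CCCC1CCC2)C=C3 | intermediate
16 | (R)-2-(2-hydroxyethyl)-5-methoxy-2-methyl-2H-furo[3,4-h]chromen-9(7H)-one | O=C1OCc2cc(OC)c3c(c12)O[C@](C)(CCO)C=C3 | intermediate
17 | (S)-2-(2-hydroxyethyl)-5-methoxy-2-methyl-3,4-dihydro-2H-furo[3,4-h]chromen-9(7H)-one | O=C1OCc2cc(OC)c3c(c12)O[C@](C)(CCO)CC3 | intermediate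
18 | (S)-2-(5-methoxy-2-methyl-9-oxo-3,4,7,9-tetrahydro-2H-furo[3,4-h]chromen-2-yl)acetaldehyde | O=C1OCc2cc(OC)c3c(c12)O[C@](C)(CC=O)CC3 | intermediate
19 | 2-methylprop-1-en-1-ylmagnesium bromide | CC(C)=C[Mg]Br | starting material
20 | (2S)-2-(2-hydroxy-4-methylpent-3-en-1-yl)-5-methoxy-2-methyl-3,4-dihydro-2H-furo[3,4-h]chromen-9(7H)-one, both carbinol epimers (formed in the flask) | O=C1OCc2cc(OC)c3c(c12)O[C@](C)(CC(O)C=C(C)C)CC3 | intermediate
21 | 1-[(2S)-7,8-bis(hydroxymethyl)-5-methoxy-2-methylchroman-2-yl]-4-methylpent-3-en-2-ol, both carbinol epimers | OCc1cc(OC)c2c(c1CO)O[C@](C)(CC(O)C=C(C)C)CC2 | intermediate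
22 | vinyl palmitate (ethenyl hexadecanoate) | CCCCCCCCCCCCCCCC(=O)OC=C | starting material
23 | [(2S)-8-(hydroxymethyl)-2-(2-hydroxy-4-methylpent-3-en-1-yl)-5-methoxy-2-methylchroman-7-yl]methyl hexadecanoate, both carbinol epimers | CCCCCCCCCCCCCCCC(=O)OCc1cc(OC)c2c(c1CO)O[C@](C)(CC(O)C=C(C)C)CC2 | intermediate
24 | [(2S)-8-formyl-2-(2-hydroxy-4-methylpent-3-en-1-yl)-5-methoxy-2-methylchroman-7-yl]methyl hexadecanoate (formed in the flask) | CCCCCCCCCCCCCCCC(=O)OCc1cc(OC)c2c(c1C=O)O[C@](C)(CC(O)C=C(C)C)CC2 | intermediate
25 | [(2S)-8-(hydroxymethyl)-5-methoxy-2-methyl-2-(4-methyl-2-oxopent-3-en-1-yl)chroman-7-yl]methyl hexadecanoate (formed in the flask) | CCCCCCCCCCCCCCCC(=O)OCc1cc(OC)c2c(c1CO)O[C@](C)(CC(=O)C=C(C)C)CC2 | intermediate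
26 | [(2S)-8-formyl-5-methoxy-2-methyl-2-(4-methyl-2-oxopent-3-en-1-yl)chroman-7-yl]methyl hexadecanoate | CCCCCCCCCCCCCCCC(=O)OCc1cc(OC)c2c(c1C=O)O[C@](C)(CC(=O)C=C(C)C)CC2 | target

**Step count**

Total steps: 13. Longest linear sequence: 12 (steps 1–3 and 5–13; step 4 makes the diynol branch).

**Steps most likely to fail**

1. Step 7 (proposed new method). The catalyst may discriminate poorly between the two enantiotopic vinyl groups. Initiation at the doubly ortho-substituted styrene may be slow. Electrocyclic ring opening and reclosure of the 2H-chromene under light or heat would erode the enantiomeric purity. Fallback with known chemistry, setting out from 13 and coming back at 14: RuCl2(H2IMes)(=CH-C6H4-2-O-i-Pr) (second-generation Hoveyda–Grubbs catalyst, 5 mol %) in CH2Cl2 at 40 °C closes the same C3=C4 bond by ordinary ring-closing metathesis and gives the racemic chromene F1. Preparative chromatography on a chiral stationary phase (amylose tris(3,5-dimethylphenylcarbamate), supercritical CO2/MeOH) then separates (R)-chromene 14 from the (S)-enantiomer F2, which is discarded. The route continues with step 8.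

2. Step 5. Capture of the propargylic cation equivalent by the hindered, hydrogen-bonded phenoxide may be slow, so that elimination and oligomerisation of the diynyl electrophile take over. Fallback that inverts the polarity of the C–O bond formation, setting out from 4 and coming back at 13: deoxyfluorination of phenol 4 with 1,3-bis(2,6-diisopropylphenyl)-2,2-difluoro-2,3-dihydro-1H-imidazole and CsF (toluene, 110 °C) gives the aryl fluoride F3, whose fluorine is flanked by two carbonyl-bearing carbons. The potassium alkoxide of commercial 3-methylpenta-1,4-dien-3-ol (KHMDS, THF, −40 → 0 °C) displaces fluoride by nucleophilic aromatic substitution and gives the aryl ether aldehyde F4. Wittig methylenation (Ph3P=CH2, THF, 0 °C) then gives triene 13, so steps 3 to 6 are bypassed.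

3. Step 12. Discrimination between the two benzylic hydroxyls may be incomplete, leading to acylation at C8–CH2OH, double acylation, or acyl migration between the neighbouring benzylic oxygens. Fallback that differentiates the two benzylic carbons by oxidation level, setting out from 20 and coming back at 24: step 11 is stopped after the Grignard stage so that hydroxy lactone 20 is isolated. Me2AlN(OMe)Me (from MeNHOMe·HCl and AlMe3, CH2Cl2, 0 °C → rt) opens the lactone to the hydroxy Weinreb amide F5, in which only the C7 carbon carries a primary alcohol. Palmitoyl chloride with 2,4,6-collidine (CH2Cl2, −40 °C) acylates this primary hydroxyl in preference to the hindered secondary one and gives the palmitate F6. Cp2Zr(H)Cl (THF, rt) reduces the tertiary amide to the aldehyde without touching the ester and gives hydroxy aldehyde 24, which is oxidised to 26 under the conditions of step 13.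

**Further compounds**

F1 | step 7 | rac-5-methoxy-2-methyl-2-vinyl-2H-furo[3,4-h]chromen-9(7H)-one | O=C1OCc2cc(OC)c3c(c12)OC(C)(C=C)C=C3
F2 | step 7 | (S)-5-methoxy-2-methyl-2-vinyl-2H-furo[3,4-h]chromen-9(7H)-one | O=C1OCc2cc(OC)c3c(c12)O[C@@](C)(C=C)C=C3
F3 | step 5 | 7-fluoro-6-formyl-5-methoxyphthalide | O=C1OCc2cc(OC)c(C=O)c(F)c12
F4 | step 5 | 6-formyl-5-methoxy-7-[(3-methylpenta-1,4-dien-3-yl)oxy]phthalide | O=C1OCc2cc(OC)c(C=O)c(OC(C)(C=C)C=C)c12
F5 | step 12 | (2S)-7-(hydroxymethyl)-2-(2-hydroxy-4-methylpent-3-en-1-yl)-N,5-dimethoxy-N,2-dimethylchroman-8-carboxamide | OCc1cc(OC)c2c(c1C(=O)N(C)OC)O[C@](C)(CC(O)C=C(C)C)CC2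
F6 | step 12 | [(2S)-2-(2-hydroxy-4-methylpent-3-en-1-yl)-5-methoxy-8-[methoxy(methyl)carbamoyl]-2-methylchroman-7-yl]methyl hexadecanoate | CCCCCCCCCCCCCCCC(=O)OCc1cc(OC)c2c(c1C(=O)N(C)OC)O[C@](C)(CC(O)C=C(C)C)CC2
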